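**Retrosynthetic overview**
- The only ring is closed last, as in the polyketide pathway: intramolecular Claisen C-acylation of a linear 5,7-dioxo chain by its terminal carboxyl derivative.
- That chain is made in the same flask by crossed Claisen of a C17 methyl ketone enolate with ethyl (S)-5-oxotetrahydrofuran-2-carboxylate (L-glutamic acid pool). The ketone methyl becomes ring C-2; the lactone supplies C-1, C-3 to C-6, the free 6-OH and the S centre.
- The methyl ketone (E)-heptadec-15-en-2-one comes from heptadec-16-en-2-one by E-selective one-position alkene isomerisation.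
- Heptadec-16-en-2-one comes from copper-catalysed sp3–sp3 coupling of undec-10-enylmagnesium bromide with 6-bromohexan-2-one.

Assumption: the target is the 6S enol tautomer drawn (= (S)-4-hydroxy-2-[(E)-hexadec-14-enoyl]cyclohexane-1,3-dione; tautomers equilibrate), and its presumed biosynthesis is Claisen ring closure of a linear 5,7-dioxoacyl thioester.

**Route**

Step 1
Reactants: 1 11-bromoundec-1-ene; 2 6-bromohexan-2-one
Product: 4 heptadec-16-en-2-one, via undec-10-enylmagnesium bromide 3 (not isolated)
Conditions: 1, Mg, THF, 23 °C; then 3 added dropwise (1 h) to 2, Li2CuCl4 (3 mol%), NMP (4 equiv), THF, 0 → 20 °C; aq NH4Cl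
Reagents that add atoms: none
Why: Copper-catalysed Kochi-type sp3–sp3 cross-coupling of a primary alkyl Grignard reagent with a primary alkyl bromide, in which slow addition and the fast cuprate displacement promoted by NMP outrun 1,2-addition to and enolisation of the methyl ketone, a chemoselectivity established for the Li2CuCl4/NMP system.

Step 2
Reactants: 4 heptadec-16-en-2-one
Product: 5 (E)-heptadec-15-en-2-one
Conditions: [(C5Me5)Ru(NCMe)(L)]PF6 (1 mol%; L = 2-(di-isopropylphosphino)-4-tert-butyl-1-methylimidazole), acetone, 40 °C, monitored by 1H NMR; silica plug; recrystallised from pentane at −20 °C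
Reagents that add atoms: none
Why: Catalytic positional alkene isomerisation by a bifunctional ruthenium phosphinoimidazole complex (ligand-assisted allylic deprotonation via an η3-allyl intermediate), in which the bulky C5Me5 ligand stops the migration after one position and gives the E-2-alkene with very high selectivity, the remote ketone being inert.

Step 3
Reactants: 5 (E)-heptadec-15-en-2-one; 6 ethyl (S)-5-oxotetrahydrofuran-2-carboxylate
Product: 10 (6S)-3,6-dihydroxy-2-[(14E)-hexadec-14-enoyl]cyclohex-2-en-1-one, via kinetic lithium enolate 7 (not isolated), via keto-lactone lithium diketonate 8 (not isolated), via dilithium triketonate alkoxide 9 (not isolated)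
Conditions: 5 (2.0 equiv), LiN(SiMe3)2 (2.0 equiv), THF, −78 °C, 45 min; 6 (1.0 equiv), −78 → 0 °C; then 23 → 50 °C, 4 h; 1 M HCl (excess 5 recovered)
Reagents that add atoms: none
Why: Proposed new method: the methyl enolate 7 is C-acylated by the activated α-oxygenated ester of 6 (crossed Claisen condensation, the second enolate equivalent serving as base) to give 8, the lithium chelate of the linear 5,7-dioxo chain, whose central carbon then attacks the lactone carbonyl, directly or after opening of the lactone by the ethoxide formed, in a six-membered-ring Claisen (Dieckmann-type) cyclisation that releases the C-6 oxygen and is driven by formation of the stabilised triketonate 9; attack on the lactone first would converge on the same product, and the S centre is carried over unchanged from 6 because no bond to it is made or broken and the adjacent enolate or alkoxide charge disfavours its deprotonation; the closest known reactions are the Claisen cyclisation of polyketo esters to acylphloroglucinols and the Lacey–Dieckmann cyclisation of α-chiral esters to 3-acyltetramic acids.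

**Compound list**
1 | 11-bromoundec-1-ene | C=CCCCCCCCCCBr | starting material
2 | 6-bromohexan-2-one | CC(=O)CCCCBr | starting material
3 | undec-10-enylmagnesium bromide (formed in situ) | C=CCCCCCCCCC[Mg]Br | intermediate
4 | heptadec-16-en-2-one | C=CCCCCCCCCCCCCCC(C)=O | intermediate
5 | (E)-heptadec-15-en-2-one | C/C=C/CCCCCCCCCCCCC(C)=O | intermediate
6 | ethyl (S)-5-oxotetrahydrofuran-2-carboxylate | CCOC(=O)[C@@H]1CCC(=O)O1 | starting material
7 | lithium (15E)-heptadeca-1,15-dien-2-olate (kinetic enolate of 5, formed in situ) | C/C=C/CCCCCCCCCCCCC(=C)O[Li] | intermediate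
8 | lithium diketonate of (5S)-5-[(16E)-3-oxooctadec-16-enoyl]oxolan-2-one (formed in situ) | [Li+].C/C=C/CCCCCCCCCCCCC(=O)[CH-]C(=O)[C@@H]1CCC(=O)O1 | intermediate
9 | dilithium salt of 10 (6-alkoxide and triketonate, formed in situ) | [Li+].[Li+].C/C=C/CCCCCCCCCCCCC(=O)[C-]1C(=O)CC[C@H]([O-])C1=O | intermediate
10 | (6S)-3,6-dihydroxy-2-[(14E)-hexadec-14-enoyl]cyclohex-2-en-1-one (CNP0389589.1) | C/C=C/CCCCCCCCCCCCC(=O)C1=C(O)CC[C@H](O)C1=O | target

**Totals**
Total step count: 3. Longest linear sequence: 3 (1 → 4 → 5 → 10).

**Steps most likely to fail, with fallbacks**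

Step 3 is the most likely to fail. The ester 6 may be enolised before it is acylated, which would erode the ee. The diketonate 8 may also close slowly onto the lactone or suffer retro-Claisen scrambling. The fallback sets out from 5 and comes back at 10, and separates the two bond formations. Commercial (S)-5-oxotetrahydrofuran-2-carboxylic acid is activated with 1,1'-carbonyldiimidazole in THF to (S)-1-(5-oxotetrahydrofuran-2-carbonyl)imidazole F1. Enolate 7 (2 equiv, made from 5 as in the route) is acylated by F1 within minutes at −78 °C. Acidic work-up gives (S)-5-[(E)-3-oxooctadec-16-enoyl]dihydrofuran-2(3H)-one F2, which is isolated and checked for ee. F2 is then cyclised in a separate Lacey–Dieckmann-type operation (KOtBu, 2.2 equiv, tBuOH/THF, 23 °C, short reaction time; 1 M HCl) to 10.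

Step 1 is second. The Grignard reagent may add to or enolise the methyl ketone of 2 despite the copper/NMP conditions. The fallback sets out from 3 (made from 1 as in the route) and comes back at 4, and carries the carbonyl as a carboxylate during the coupling. 3 is coupled (Li2CuCl4 cat., THF, −20 → 0 °C) with 5-bromopentanoic acid that has first been deprotonated with MeMgCl, giving hexadec-15-enoic acid F3. F3 with MeLi (2.2 equiv, Et2O, 0 °C; Me3SiCl quench, then aq HCl) gives 4.

Step 2 is third. Incomplete or over-run isomerisation would leave positional or Z isomers that are hard to remove. The fallback sets out from 2 and comes back at 5, bypassing 4, and makes the E-alkene by alkyne reduction. Commercial dec-9-yn-1-ol is C-methylated through its dianion (n-BuLi, 2.1 equiv, THF/DMPU; MeI) to undec-9-yn-1-ol F4. Na in liquid NH3 reduces F4 to (E)-undec-9-en-1-ol F5 (trans from dissolving-metal reduction). CBr4/PPh3 in CH2Cl2 converts F5 into (E)-11-bromoundec-2-ene F6. Mg in THF gives (E)-undec-9-enylmagnesium bromide F7, which is coupled with 2 under the step 1 conditions to give 5 directly.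

**Further compounds**
F1 | step 3 | (S)-1-(5-oxotetrahydrofuran-2-carbonyl)imidazole | O=C([C@@H]1CCC(=O)O1)n1ccnc1
F2 | step 3 | (S)-5-[(E)-3-oxooctadec-16-enoyl]dihydrofuran-2(3H)-one | C/C=C/CCCCCCCCCCCCC(=O)CC(=O)[C@@H]1CCC(=O)O1
F3 | step 1 | hexadec-15-enoic acid | C=CCCCCCCCCCCCCCC(=O)O
F4 | step 2 | undec-9-yn-1-ol | CC#CCCCCCCCCO
F5 | step 2 | (E)-undec-9-en-1-ol | C/C=C/CCCCCCCCO
F6 | step 2 | (E)-11-bromoundec-2-ene | C/C=C/CCCCCCCCBr
F7 | step 2 | (E)-undec-9-enylmagnesium bromide | C/C=C/CCCCCCCC[Mg]Br
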